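**Assumption (remark on the chemistry):** the tetronic acid hydroxyl is carried as its methyl ether through the organometallic step, so the key step joins the methyl ether of the alkynyl tetronic acid (16) to the iodide and gives the methyl ether of the target (29), which is demethylated last. The bonds formed in the key step are unchanged. 3-Methyltetronic acid, hept-6-ynoic acid, (R)-4-benzyloxazolidin-2-one, (S)-(−)-β-citronellene and 3-bromofuran are taken as commercial.

## Retrosynthetic overview

1. Target 31 comes from its 4-O-methyl ether 29 by thiolate demethylation.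
2. 29 comes from terminal alkyne 16 and E-alkenyl iodide 26. The strategy rests on the diene C11(CH3)=C12–C13=C14 of the chain (numbered C6–C18 from ring carbon C5 to the furan): an E trisubstituted alkene with its methyl on C11, flanked by the saturated CH2 C10, joined to an E disubstituted alkene. Syn methyl–aluminium addition to C11≡C12 and palladium coupling form C11–CH3 and C12–C13.
3. 16 comes from methyl tetronate 3 and (R)-2-methylhept-6-ynal 11 by aldol addition and dehydration; C7 is set by an Evans methylation.
4. 26 comes from (S)-β-citronellene 17 (which supplies C15) and 3-bromofuran 21: selective ozonolysis, alkyl–furyl Negishi coupling, cross-metathesis with vinyl-Bpin, iododeboronation.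
5. Ring order: no ring is formed in the route; the butenolide ring (from 3-methyltetronic acid 1) and the furan ring (from 21) are bought in.

Key step: step 13

## Route

**Step 1**
Reactants: 1 4-hydroxy-3-methylfuran-2(5H)-one (3-methyltetronic acid)
Product: 3 4-methoxy-3-methylfuran-2(5H)-one, via potassium tetronate 2 (not isolated)
Conditions: Me2SO4, K2CO3, acetone, reflux
Reagents that add atoms: dimethyl sulfate, COS(=O)(=O)OC
Why: O-alkylation of the vinylogous carboxylate (Williamson-type methylation) should go at O4 because the hard sulfate electrophile favours the enolate oxygen over C3.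

**Step 2**
Reactants: 4 hept-6-ynoic acid; 5 (R)-4-benzyloxazolidin-2-one
Product: 7 (4R)-4-benzyl-3-(hept-6-ynoyl)oxazolidin-2-one, via mixed pivalic anhydride 6 (not isolated)
Conditions: t-BuCOCl, Et3N, THF, −20 °C; then LiCl, 5, −20 °C to rt
Reagents that add atoms: none
Why: Mixed-anhydride N-acylation of the oxazolidinone (pivaloyl chloride/LiCl/Et3N protocol) should deliver the imide because the nucleophile attacks the unhindered heptynoyl carbonyl and not the pivaloyl one.

**Step 3**
Reactants: 7 (4R)-4-benzyl-3-(hept-6-ynoyl)oxazolidin-2-one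
Product: 9 (4R)-4-benzyl-3-[(2R)-2-methylhept-6-ynoyl]oxazolidin-2-one, via sodium Z-enolate 8 (not isolated)
Conditions: NaN(SiMe3)2 (1.05 equiv), THF, −78 °C; MeI, −78 °C
Reagents that add atoms: iodomethane, CI
Why: Evans asymmetric alkylation: the chelated Z-enolate is methylated on the face opposite the C4 benzyl group, which sets the future C7 as R, while the alkyne C–H is too weakly acidic to compete with the imide α-hydrogen; the minor diastereomer is removed by chromatography.

**Step 4**
Reactants: 9 (4R)-4-benzyl-3-[(2R)-2-methylhept-6-ynoyl]oxazolidin-2-one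
Product: 10 (2R)-2-methylhept-6-yn-1-ol
Conditions: LiBH4, MeOH (1 equiv), Et2O, 0 °C
Reagents that add atoms: none
Why: Reductive removal of the Evans auxiliary by hydride attack on the exocyclic acyl carbonyl should give the primary alcohol without touching the α-stereocenter or the alkyne.

**Step 5**
Reactants: 10 (2R)-2-methylhept-6-yn-1-ol
Product: 11 (2R)-2-methylhept-6-ynal
Conditions: TEMPO (10 mol%), PhI(OAc)2, CH2Cl2, rt; used crude
Reagents that add atoms: none
Why: TEMPO-catalysed oxidation with PhI(OAc)2 (oxoammonium oxidation) stops at the aldehyde under non-basic conditions, so the α-stereocenter should survive.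

**Step 6**
Reactants: 3 4-methoxy-3-methylfuran-2(5H)-one; 11 (2R)-2-methylhept-6-ynal
Product: 14 5-[(2R)-1-hydroxy-2-methylhept-6-ynyl]-4-methoxy-3-methylfuran-2(5H)-one (aldol diastereomer mixture), via lithium furanolate 12 (not isolated), via lithium aldolate 13 (not isolated)
Conditions: LDA, THF, −78 °C; then 11, −78 °C; aq. NH4Cl
Reagents that add atoms: none
Why: Aldol addition of the C5-lithiated methyl tetronate to the aldehyde at −78 °C should outrun enolisation of 11; the two new stereocenters (C5 and the carbinol carbon) form unselectively and are both erased in step 7.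

**Step 7**
Reactants: 14 5-[(2R)-1-hydroxy-2-methylhept-6-ynyl]-4-methoxy-3-methylfuran-2(5H)-one
Product: 16 (5Z)-4-methoxy-3-methyl-5-[(2R)-2-methylhept-6-ynylidene]furan-2(5H)-one, via mesylate 15 (not isolated)
Conditions: MsCl, Et3N, CH2Cl2, 0 °C; then DBU, 0 °C to rt
Reagents that add atoms: none
Why: Mesylation and E1cB elimination through the extended dienolate should give the conjugated 5-ylidene butenolide with Z geometry, because the branched C7 substituent avoids the C4 methoxy group; any E isomer is separated by chromatography.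

**Step 8**
Reactants: 17 (S)-β-citronellene
Product: 19 (4S)-4-methylhex-5-en-1-ol, via aldehyde 18 (not isolated)
Conditions: O3, CH2Cl2/MeOH, −78 °C (stopped at the indicator-dye end point); Me2S; then NaBH4 (excess), 0 °C
Reagents that add atoms: ozone, [O-][O+]=O
Why: Chemoselective ozonolysis: electrophilic ozone cleaves the electron-rich trisubstituted alkene faster than the vinyl group, and borohydride reduction gives the alcohol with the C15 stereocenter taken unchanged from the chiral pool.

**Step 9**
Reactants: 19 (4S)-4-methylhex-5-en-1-ol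
Product: 20 (3S)-6-iodo-3-methylhex-1-ene
Conditions: I2, PPh3, imidazole, CH2Cl2, 0 °C to rt
Reagents that add atoms: iodine, II
Why: Appel-type iodination (SN2 displacement of the alkoxyphosphonium by iodide) is reliable for an unhindered primary alcohol.

**Step 10**
Reactants: 20 (3S)-6-iodo-3-methylhex-1-ene; 21 3-bromofuran
Product: 24 3-[(4S)-4-methylhex-5-enyl]furan, via alkyllithium 22 (not isolated), via alkylzinc bromide 23 (not isolated)
Conditions: t-BuLi (2.1 equiv), Et2O, −78 °C; ZnBr2, THF, −78 to 0 °C; then 21, Pd(dppf)Cl2 (3 mol%), THF, rt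
Reagents that add atoms: none
Why: Negishi alkyl–heteroaryl coupling: iodine–lithium exchange at −78 °C (too cold for the hexenyllithium to cyclise) and transmetalation to zinc give a primary alkylzinc, which Pd(dppf)Cl2 should couple with 3-bromofuran faster than β-hydride elimination.

**Step 11**
Reactants: 24 3-[(4S)-4-methylhex-5-enyl]furan
Product: 25 2-[(1E,3S)-6-(furan-3-yl)-3-methylhex-1-enyl]-4,4,5,5-tetramethyl-1,3,2-dioxaborolane
Conditions: vinyl-Bpin (2 equiv), second-generation Grubbs catalyst (5 mol%), CH2Cl2, 40 °C
Reagents that add atoms: 4,4,5,5-tetramethyl-2-vinyl-1,3,2-dioxaborolane, C=CB1OC(C)(C)C(C)(C)O1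
Why: Olefin cross-metathesis of a terminal alkene with vinyl pinacol boronate is E-selective, the allylic methyl branch slows homodimerisation, and the furan is inert to the ruthenium carbene.

**Step 12**
Reactants: 25 2-[(1E,3S)-6-(furan-3-yl)-3-methylhex-1-enyl]-4,4,5,5-tetramethyl-1,3,2-dioxaborolane
Product: 26 3-[(4S,5E)-6-iodo-4-methylhex-5-enyl]furan
Conditions: NaOH (3 M aq.), THF, 0 °C; then I2 in THF, 0 °C, dark; aq. Na2S2O3
Reagents that add atoms: iodine, II
Why: Iododeboronation of the hydroxide-activated E-alkenyl boronate with iodine proceeds with retention of alkene geometry, and slow addition of iodine to the activated boronate should keep it away from the furan.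

**Step 13**
Reactants: 16 (5Z)-4-methoxy-3-methyl-5-[(2R)-2-methylhept-6-ynylidene]furan-2(5H)-one; 26 3-[(4S,5E)-6-iodo-4-methylhex-5-enyl]furan
Product: 29 (5Z)-5-[(2R,6E,8E,10S)-13-(furan-3-yl)-2,6,10-trimethyltrideca-6,8-dienylidene]-4-methoxy-3-methylfuran-2(5H)-one, via alkenylalane 27 (not isolated), via alkenylzinc chloride 28 (not isolated)
Conditions: 16 (1.3 equiv), Me3Al (3 equiv per 16), Cp2ZrCl2 (0.3 equiv), CH2Cl2, 0 °C to rt; volatiles removed in vacuo; then 26 (1.0 equiv), ZnCl2, Pd(PPh3)4 (5 mol%), THF, rt; aq. NH4Cl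
Reagents that add atoms: trimethylaluminium, C[Al](C)C
Why: Cp2ZrCl2 and Me3Al form a zirconium–methyl/aluminium species that adds methyl and metal syn across the terminal C11≡C12 alkyne (Negishi zirconium-catalysed methylalumination), methyl to the internal carbon C11 and aluminium to C12, so alane 27 has the E geometry by construction. After excess Me3Al is stripped, ZnCl2 converts 27 into alkenylzinc 28, zerovalent palladium inserts into the C13–I bond of 26, and transmetalation and reductive elimination join C12 to C13 with retention at both alkenes (Negishi alkenyl–alkenyl coupling, the standard entry to methyl-branched E,E-1,3-dienes). No ring is closed and no stereocenter is created; C7 and C15 lie away from the reacting carbons and should be untouched. The step needs regioselective carbometalation, which the unbranched propargylic CH2 (C10) secures. It also needs chemoselectivity for the alkyne, which should hold because the ylidene methyl tetronate is a donor-substituted vinylogous carbonate that is not a substrate for methylalumination and simple or conjugated alkenes do not carbometalate under these conditions. Using 16 in slight excess and removing Me3Al before 26 is added should suppress methyl transfer to the iodide.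

**Step 14**
Reactants: 29 (5Z)-5-[(2R,6E,8E,10S)-13-(furan-3-yl)-2,6,10-trimethyltrideca-6,8-dienylidene]-4-methoxy-3-methylfuran-2(5H)-one
Product: 31 CNP0223721.1 (5Z)-5-[(2R,6E,8E,10S)-13-(furan-3-yl)-2,6,10-trimethyltrideca-6,8-dienylidene]-4-hydroxy-3-methylfuran-2(5H)-one, via lithium tetronate 30 (not isolated)
Conditions: n-PrSLi (from n-PrSH, n-BuLi), HMPA, rt; then 1 M HCl, 0 °C
Reagents that add atoms: none
Why: SN2 O-demethylation of the vinylogous methyl ester by the soft thiolate, with the tetronate as leaving group, should free the acid on acidification without touching the alkenes, the furan or either stereocenter.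

## Compound list

1 | 4-hydroxy-3-methylfuran-2(5H)-one (3-methyltetronic acid) | CC1=C(O)COC1=O | starting material
2 | potassium 3-methyltetronate | CC1=C([O-])COC1=O.[K+] | intermediate
3 | 4-methoxy-3-methylfuran-2(5H)-one | CC1=C(OC)COC1=O | intermediate
4 | hept-6-ynoic acid | C#CCCCCC(=O)O | starting material
5 | (R)-4-benzyloxazolidin-2-one | O=C1N[C@H](Cc2ccccc2)CO1 | starting material
6 | hept-6-ynoic pivalic anhydride | C#CCCCCC(=O)OC(=O)C(C)(C)C | intermediate
7 | (4R)-4-benzyl-3-(hept-6-ynoyl)oxazolidin-2-one | C#CCCCCC(=O)N1[C@H](Cc2ccccc2)COC1=O | intermediate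
8 | sodium (Z)-enolate of 7 | [Na+].[O-]/C(=C\CCCC#C)N1[C@H](Cc2ccccc2)COC1=O | intermediate
9 | (4R)-4-benzyl-3-[(2R)-2-methylhept-6-ynoyl]oxazolidin-2-one | O=C([C@H](C)CCCC#C)N1[C@H](Cc2ccccc2)COC1=O | intermediate
10 | (2R)-2-methylhept-6-yn-1-ol | OC[C@H](C)CCCC#C | intermediate
11 | (2R)-2-methylhept-6-ynal | O=C[C@H](C)CCCC#C | intermediate
12 | lithium 4-methoxy-3-methylfuran-2-olate | [Li+].[O-]c1occ(OC)c1C | intermediate
13 | lithium alkoxide of aldol 14 | CC1=C(OC)C(C([O-])[C@H](C)CCCC#C)OC1=O.[Li+] | intermediate
14 | 5-[(2R)-1-hydroxy-2-methylhept-6-ynyl]-4-methoxy-3-methylfuran-2(5H)-one (mixture at C5 and the carbinol carbon) | CC1=C(OC)C(C(O)[C@H](C)CCCC#C)OC1=O | intermediate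
15 | methanesulfonate of 14 | CC1=C(OC)C(C(OS(C)(=O)=O)[C@H](C)CCCC#C)OC1=O | intermediate
16 | (5Z)-4-methoxy-3-methyl-5-[(2R)-2-methylhept-6-ynylidene]furan-2(5H)-one | CC1=C(OC)/C(=C/[C@H](C)CCCC#C)OC1=O | intermediate
17 | (S)-β-citronellene, (3S)-3,7-dimethylocta-1,6-diene | C=C[C@@H](C)CCC=C(C)C | starting material
18 | (4S)-4-methylhex-5-enal | C=C[C@@H](C)CCC=O | intermediate
19 | (4S)-4-methylhex-5-en-1-ol | C=C[C@@H](C)CCCO | intermediate
20 | (3S)-6-iodo-3-methylhex-1-ene | C=C[C@@H](C)CCCI | intermediate
21 | 3-bromofuran | Brc1ccoc1 | starting material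
22 | [(4S)-4-methylhex-5-enyl]lithium | C=C[C@@H](C)CCC[Li] | intermediate
23 | [(4S)-4-methylhex-5-enyl]zinc bromide | C=C[C@@H](C)CCC[Zn]Br | intermediate
24 | 3-[(4S)-4-methylhex-5-enyl]furan | C=C[C@@H](C)CCCc1ccoc1 | intermediate
25 | 2-[(1E,3S)-6-(furan-3-yl)-3-methylhex-1-enyl]-4,4,5,5-tetramethyl-1,3,2-dioxaborolane | CC1(C)OB(/C=C/[C@@H](C)CCCc2ccoc2)OC1(C)C | intermediate
26 | 3-[(4S,5E)-6-iodo-4-methylhex-5-enyl]furan | I/C=C/[C@@H](C)CCCc1ccoc1 | intermediate
27 | dimethyl{(1E,6R)-7-[(2Z)-3-methoxy-4-methyl-5-oxofuran-2(5H)-ylidene]-2,6-dimethylhept-1-enyl}alane | CC1=C(OC)/C(=C/[C@H](C)CCC/C(C)=C/[Al](C)C)OC1=O | intermediate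
28 | chloro{(1E,6R)-7-[(2Z)-3-methoxy-4-methyl-5-oxofuran-2(5H)-ylidene]-2,6-dimethylhept-1-enyl}zinc | CC1=C(OC)/C(=C/[C@H](C)CCC/C(C)=C/[Zn]Cl)OC1=O | intermediate
29 | (5Z)-5-[(2R,6E,8E,10S)-13-(furan-3-yl)-2,6,10-trimethyltrideca-6,8-dienylidene]-4-methoxy-3-methylfuran-2(5H)-one | CC1=C(OC)/C(=C/[C@H](C)CCC/C(C)=C/C=C/[C@@H](C)CCCc2ccoc2)OC1=O | intermediate
30 | lithium tetronate of 31 | CC1=C([O-])/C(=C/[C@H](C)CCC/C(C)=C/C=C/[C@@H](C)CCCc2ccoc2)OC1=O.[Li+] | intermediate
31 | CNP0223721.1, (5Z)-5-[(2R,6E,8E,10S)-13-(furan-3-yl)-2,6,10-trimethyltrideca-6,8-dienylidene]-4-hydroxy-3-methylfuran-2(5H)-one | CC1=C(O)/C(=C/[C@H](C)CCC/C(C)=C/C=C/[C@@H](C)CCCc2ccoc2)OC1=O | target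

## Step count and risks

Total steps: 14. Longest linear sequence: 8 steps (steps 2–7, 13 and 14, from hept-6-ynoic acid 4); the iodide branch is 5 steps (8–12) before the union.

**Step 13 (key step).** The Lewis-acidic Me3Al/zirconocene mixture may complex or attack the lactone carbonyl of 16 and so stall or divert the carbometalation, and residual Me3Al may transfer methyl to 26 during the coupling. The fallback sets out from alkynol 10 (with iodide 26) and comes back at 29. The same methylalumination–coupling would be run one stage earlier, on a free alkynol, where it is routine. Alcohol 10 with Me3Al (3.5 equiv) and Cp2ZrCl2 in CH2Cl2 should give the aluminium alkoxide–alkenylalane F1. After evaporation this is coupled with 26 (ZnCl2, Pd(PPh3)4, THF) to give dienol F2. Oxidation with TEMPO/PhI(OAc)2 gives dienal F3, and addition of lithium furanolate 12 (from 3 and LDA, −78 °C) gives aldol F4. Mesylation to mesylate F5 and DBU elimination then return to 29, from which step 14 follows unchanged.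

**Step 12.** Electrophilic iodination or oxidation of the electron-rich furan ring by iodine/hypoiodite may compete with substitution at boron. The fallback sets out from alkene 24 and comes back at 26 without any electrophilic halogen. Dihydroxylation and periodate cleavage (OsO4 2 mol%, NaIO4, 2,6-lutidine, dioxane/H2O), passing through diol F6, should give aldehyde F7. Takai olefination (CrCl2, CHI3, THF, 0 °C to rt) converts F7 into the E-alkenyl iodide 26.

**Step 8.** Over-oxidation may occur, with ozone also cleaving the vinyl group once the trisubstituted alkene is consumed. The fallback sets out from citronellene 17 and comes back at alcohol 19. The alkenes are differentiated by epoxidation instead: mCPBA (1.0 equiv, CH2Cl2, 0 °C) reacts far faster at the trisubstituted alkene and should give epoxide F8. H5IO6 in THF/H2O cleaves F8 to aldehyde 18, and NaBH4 reduction gives 19.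

## Further compounds

F1 | step 13 | dimethylaluminium (2R,6E)-7-(dimethylalumanyl)-2,6-dimethylhept-6-en-1-olate | C[Al](C)OC[C@H](C)CCC/C(C)=C/[Al](C)C
F2 | step 13 | (2R,6E,8E,10S)-13-(furan-3-yl)-2,6,10-trimethyltrideca-6,8-dien-1-ol | OC[C@H](C)CCC/C(C)=C/C=C/[C@@H](C)CCCc1ccoc1
F3 | step 13 | (2R,6E,8E,10S)-13-(furan-3-yl)-2,6,10-trimethyltrideca-6,8-dienal | O=C[C@H](C)CCC/C(C)=C/C=C/[C@@H](C)CCCc1ccoc1
F4 | step 13 | 5-[(2R,6E,8E,10S)-13-(furan-3-yl)-1-hydroxy-2,6,10-trimethyltrideca-6,8-dienyl]-4-methoxy-3-methylfuran-2(5H)-one (mixture at C5 and the carbinol carbon) | CC1=C(OC)C(C(O)[C@H](C)CCC/C(C)=C/C=C/[C@@H](C)CCCc2ccoc2)OC1=O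
F5 | step 13 | methanesulfonate of F4 | CC1=C(OC)C(C(OS(C)(=O)=O)[C@H](C)CCC/C(C)=C/C=C/[C@@H](C)CCCc2ccoc2)OC1=O
F6 | step 12 | (3S)-6-(furan-3-yl)-3-methylhexane-1,2-diol (both C2 epimers) | OCC(O)[C@@H](C)CCCc1ccoc1
F7 | step 12 | (2S)-5-(furan-3-yl)-2-methylpentanal | O=C[C@@H](C)CCCc1ccoc1
F8 | step 8 | 2,2-dimethyl-3-[(3S)-3-methylpent-4-enyl]oxirane (both oxirane epimers) | C=C[C@@H](C)CCC1OC1(C)C
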